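Compare the target peaks of the two earlier runs before charging the new flask, and set the reading times around the peak.

| flask | substrate | remark | time |
|---|---|---|---|
| Thursday's | 1.5 M | run made earlier |  |
| Wednesday's | 2.4 M | run made earlier |  |
| flask | 1.1 M |  | 5.0 min |

| run | time / min | target / % |
|---|---|---|
| Thursday's | 0.200 | 6.3 |
| Thursday's | 0.333 | 8.3 |
| Thursday's | 0.667 | 10.4 |
| Thursday's | 1.00 | 9.6 |
| Thursday's | 2.00 | 9.2 |
| Thursday's | 3.00 | 8.0 |
| Wednesday's | 0.200 | 4.3 |
| Wednesday's | 0.333 | 5.8 |
| Wednesday's | 0.667 | 7.2 |
| Wednesday's | 1.00 | 7.3 |
| Wednesday's | 2.00 | 6.7 |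
| Wednesday's | 3.00 | 5.2 |

(each reading ± 0.3 percentage points)

- time up to 5.0 min at which target stands highest
- the amount of target, in percent of the substrate charged, at that time

- what was read earlier has a scatter of 0.3 percentage points, one standard deviation

Thursday's highest target reading is 10.4% at c_substrate = 1.5 M, while Wednesday's is 7.3% at 2.4 M, so the richer charge reads lower. The slope of ln(peak yield) against ln c_substrate between these readings, taken with its sign reversed, is 0.753; this is the dilution exponent, an apparent order of the yield. My own reckoning carries Thursday's reading to 1.1 M with it and gives 13.1%. The forecast stands lower, at 12.7% after 0.9 min; it starts from a peak of about 10.2% at Thursday's charge and an exponent of about 0.7, not from the reading and the exponent above: “Extrapolating to 1.1 M gives 10.2×1.24≈12.7%”.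

This flask stands highest at 0.870 min, with 12.3% of target.

    2 substrate → self-condensation product (k = 0.200 L mol⁻¹ s⁻¹)
    intermediate ⇌ target (K = 1.70, k = 0.100 s⁻¹)
    substrate → intermediate (k = 0.0470 s⁻¹)
    intermediate ⇌ isomer of the product (K = 2.30, k = 0.0100 s⁻¹)
    substrate + intermediate → side product (k = 0.0190 L mol⁻¹ s⁻¹)

At the start of this flask, 2 substrate → self-condensation product uses substrate at 9.4 times the rate of substrate → intermediate. Carrying the flask's 12.3% to a neighbouring flask charged at 0.66 M with the exponent 0.753 gives 18.1%, and that neighbouring flask reaches 16.6%.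

(The numbers in the tables are simulated with constants of no real substance; scatter was added.)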